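**Retrosynthetic overview**
1. The strategy rests on the aryl ester linkage C8a–O1–C2 of the pyranone ring. O1 is inserted late, between carbonyl carbon C1 and ring-fusion carbon C7a of a 3-arylindan-1-one whose benzylic C3 (the future C4) already carries the 3,4-dimethoxyphenyl group.
2. Target ⇒ O8-benzyl coumarin (hydrogenolysis) ⇒ 4-arylchroman-2-one (C3–C4 dehydrogenation) ⇒ 7-benzyloxy-3-arylindan-1-one (Baeyer–Villiger ring expansion).
3. Indanone ⇒ chalcone (C3–C3a, Nazarov-type closure onto the only free ortho carbon of ring A) ⇒ 2',3',5'-trioxygenated acetophenone + veratraldehyde (Claisen–Schmidt). O7 passes through the hot acid as a methyl ether and is exchanged for benzyl afterwards by carbonyl-directed BCl3 cleavage.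
4. Acetophenone ⇒ 2'-hydroxy-5'-methoxyacetophenone by phenol-directed C3' bromination and copper-catalysed methoxylation, which fixes the 2',3',5' pattern without relying on a Fries migration.
5. Ring order: ring A (bought) → five-membered ketone ring → six-membered lactone by one-atom enlargement → aromatic pyranone.

Key step: step 8

Remark: the target has no stereocentre. The aldol adduct, all indanones, the Criegee adduct (a mixture of diastereomers) and the chromanone are carried as racemates, and the single carbon stereocentre is erased in step 9.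

**Step 1**
Reactants: 1 2'-hydroxy-5'-methoxyacetophenone
Product: 2 1-(3-bromo-2-hydroxy-5-methoxyphenyl)ethan-1-one
Conditions: NBS (1.05 equiv), MeCN, 0 °C → rt, dark
Reagents that add atoms: N-bromosuccinimide, O=C1CCC(=O)N1Br
Why: Electrophilic aromatic bromination in which the free phenol is the strongest director, its para position is blocked by methoxy and C3' is also meta to the acetyl group, so bromine should enter at C3' only; a Lewis-acid Fries rearrangement of 2,4-dimethoxyphenyl acetate could not guarantee this pattern, because its two methoxy groups steer an acylium ion to the carbon meta to the phenol oxygen.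

**Step 2**
Reactants: 2 1-(3-bromo-2-hydroxy-5-methoxyphenyl)ethan-1-one
Product: 3 1-(2-hydroxy-3,5-dimethoxyphenyl)ethan-1-one
Conditions: NaOMe (25 % in MeOH, 5 equiv), CuBr (0.2 equiv), NMP, 110 °C, N2; then 1 M HCl
Reagents that add atoms: sodium methoxide, C[O-].[Na+]
Why: Ullmann-type copper-catalysed methoxylation of an ortho-bromophenolate, the reaction type that converts 5-bromovanillin into syringaldehyde; the substrate reacts as its phenolate, which also damps self-condensation of the methyl ketone.

**Step 3**
Reactants: 3 1-(2-hydroxy-3,5-dimethoxyphenyl)ethan-1-one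
Product: 4 1-(2,3,5-trimethoxyphenyl)ethan-1-one
Conditions: MeI (1.5 equiv), K2CO3 (2 equiv), DMF, 40 °C
Reagents that add atoms: iodomethane, CI
Why: Williamson etherification; methyl is chosen to carry this oxygen because a benzyl ether ortho to a protonated carbonyl would be lost in the hot trifluoroacetic acid of step 5, and the freed 2'-hydroxychalcone would drain into the flavanone.

**Step 4**
Reactants: 4 1-(2,3,5-trimethoxyphenyl)ethan-1-one; 5 3,4-dimethoxybenzaldehyde
Product: 7 (E)-3-(3,4-dimethoxyphenyl)-1-(2,3,5-trimethoxyphenyl)prop-2-en-1-one, via aldol adduct 6 (not isolated)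
Conditions: KOH (50 % aq), EtOH, rt
Reagents that add atoms: none
Why: Claisen–Schmidt condensation of a methyl ketone with a non-enolisable aldehyde, in which E1cB dehydration of aldol adduct 6 gives the conjugated E alkene as the thermodynamic product.

**Step 5**
Reactants: 7 (E)-3-(3,4-dimethoxyphenyl)-1-(2,3,5-trimethoxyphenyl)prop-2-en-1-one
Product: 8 3-(3,4-dimethoxyphenyl)-4,6,7-trimethoxy-2,3-dihydro-1H-inden-1-one (racemic)
Conditions: CF3CO2H (neat), sealed tube, 100 °C
Reagents that add atoms: none
Why: Nazarov-type cationic cyclisation of an O-protonated chalcone, known for 3',5'-dialkoxychalcones in trifluoroacetic acid: the only free ortho carbon C6' (ortho to the 5'-methoxy and para to the 3'-methoxy group) attacks the β-carbon, whose cation is stabilised by the 4-methoxy donor, forming C3–C3a and setting C3 as a racemate because nothing in the substrate is chiral.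

**Step 6**
Reactants: 8 3-(3,4-dimethoxyphenyl)-4,6,7-trimethoxy-2,3-dihydro-1H-inden-1-one
Product: 10 3-(3,4-dimethoxyphenyl)-7-hydroxy-4,6-dimethoxy-2,3-dihydro-1H-inden-1-one (racemic), via dichloroboryl aryloxide 9 (not isolated)
Conditions: BCl3 (1 M in CH2Cl2, 1.5 equiv), CH2Cl2, −78 → 0 °C; then H2O
Reagents that add atoms: none
Why: Carbonyl-directed aryl methyl ether cleavage in which BCl3 bridges the ketone oxygen and the peri C7 methoxy oxygen and chloride removes that methyl group, which is also the most crowded, out-of-plane one; this selectivity is known for ortho-methoxy aryl ketones, including five-membered-ring ketones such as fluorenones.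

**Step 7**
Reactants: 10 3-(3,4-dimethoxyphenyl)-7-hydroxy-4,6-dimethoxy-2,3-dihydro-1H-inden-1-one; 11 benzyl bromide
Product: 12 7-(benzyloxy)-3-(3,4-dimethoxyphenyl)-4,6-dimethoxy-2,3-dihydro-1H-inden-1-one (racemic)
Conditions: K2CO3 (2 equiv), DMF, 60 °C, N2
Reagents that add atoms: none
Why: Williamson etherification of the hydrogen-bonded phenol with a reactive benzylic halide, K2CO3 being too weak a base to cause alkylation at C2 of the indanone.

**Step 8**
Reactants: 12 7-(benzyloxy)-3-(3,4-dimethoxyphenyl)-4,6-dimethoxy-2,3-dihydro-1H-inden-1-one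
Product: 14 8-(benzyloxy)-4-(3,4-dimethoxyphenyl)-5,7-dimethoxychroman-2-one (racemic), via Criegee adduct 13 (not isolated)
Conditions: mCPBA (2.5 equiv), TsOH·H2O (0.2 equiv), CH2Cl2, 0–5 °C, dark; aq Na2SO3/NaHCO3 quench
Reagents that add atoms: 3-chloroperoxybenzoic acid, OOC(=O)c1cccc(Cl)c1
Why: Baeyer–Villiger oxidation: the acid-activated C1 carbonyl adds the peracid to give Criegee adduct 13, and C7a then shifts from C1 to the proximal peroxide oxygen while 3-chlorobenzoate departs, so that C8a–O1 and O1–C2 are made in one event. The closest known reaction type is the peracid ring expansion of 1-indanones, 3-aryl-1-indanones included, to 3,4-dihydrocoumarins. The six-membered lactone is not closed by a cyclisation but by a 1,2-shift that enlarges the five-membered ketone ring by one oxygen atom. No stereocentre is formed; the racemic C3 centre is not touched and becomes C4 of 14. The step needs migration of C7a rather than of the C2 methylene group, which is secured by the higher migratory aptitude of an aryl carbon bearing the ortho benzyloxy donor over a primary alkyl carbon, the O–O bond being free to align antiperiplanar to either ring bond. It also needs oxidation of the ketone rather than of the arenes, which is secured by masking every phenol, by the carbonyl group that deactivates ring A until insertion has occurred, and by low temperature with mCPBA and only catalytic sulfonic acid instead of a stronger hydroxylating peracid.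

**Step 9**
Reactants: 14 8-(benzyloxy)-4-(3,4-dimethoxyphenyl)-5,7-dimethoxychroman-2-one
Product: 15 8-(benzyloxy)-4-(3,4-dimethoxyphenyl)-5,7-dimethoxy-2H-chromen-2-one
Conditions: DDQ (2 equiv), 1,4-dioxane, 90 °C
Reagents that add atoms: none
Why: DDQ dehydrogenation, known for 4-aryl-3,4-dihydrocoumarins: hydride is taken from the doubly benzylic C4–H, whose cation is stabilised by the 5-, 7- and 4'-methoxy groups, and loss of a C3 proton gives the aromatic pyranone and erases the stereocentre, while the unactivated benzyl ether reacts far more slowly.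

**Step 10**
Reactants: 15 8-(benzyloxy)-4-(3,4-dimethoxyphenyl)-5,7-dimethoxy-2H-chromen-2-one
Product: 16 8-hydroxy-5,7,3',4'-tetramethoxy-4-phenylcoumarin
Conditions: H2 (1 atm), 10 % Pd/C, EtOAc–MeOH, rt, stopped after one equivalent of H2
Reagents that add atoms: none
Why: Catalytic hydrogenolysis of an aryl benzyl ether, whose benzylic C–O bond should be cleaved faster than the trisubstituted C3–C4 double bond, shielded by the aryl group and the 5-methoxy group, is saturated.

**Compound list**
1 | 1-(2-hydroxy-5-methoxyphenyl)ethan-1-one (2'-hydroxy-5'-methoxyacetophenone) | CC(=O)c1cc(OC)ccc1O | starting material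
2 | 1-(3-bromo-2-hydroxy-5-methoxyphenyl)ethan-1-one | CC(=O)c1cc(OC)cc(Br)c1O | intermediate
3 | 1-(2-hydroxy-3,5-dimethoxyphenyl)ethan-1-one | CC(=O)c1cc(OC)cc(OC)c1O | intermediate
4 | 1-(2,3,5-trimethoxyphenyl)ethan-1-one | CC(=O)c1cc(OC)cc(OC)c1OC | intermediate
5 | 3,4-dimethoxybenzaldehyde (veratraldehyde) | COc1ccc(C=O)cc1OC | starting material
6 | 3-(3,4-dimethoxyphenyl)-3-hydroxy-1-(2,3,5-trimethoxyphenyl)propan-1-one (aldol adduct, racemic, not isolated) | COc1ccc(C(O)CC(=O)c2cc(OC)cc(OC)c2OC)cc1OC | intermediate
7 | (E)-3-(3,4-dimethoxyphenyl)-1-(2,3,5-trimethoxyphenyl)prop-2-en-1-one | COc1ccc(/C=C/C(=O)c2cc(OC)cc(OC)c2OC)cc1OC | intermediate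
8 | 3-(3,4-dimethoxyphenyl)-4,6,7-trimethoxy-2,3-dihydro-1H-inden-1-one (racemic) | COc1ccc(C2CC(=O)c3c(OC)c(OC)cc(OC)c32)cc1OC | intermediate
9 | 7-[(dichloroboranyl)oxy]-3-(3,4-dimethoxyphenyl)-4,6-dimethoxy-2,3-dihydro-1H-inden-1-one (boron also bound by the C1 carbonyl oxygen; racemic, not isolated) | COc1ccc(C2CC(=O)c3c(OB(Cl)Cl)c(OC)cc(OC)c32)cc1OC | intermediate
10 | 3-(3,4-dimethoxyphenyl)-7-hydroxy-4,6-dimethoxy-2,3-dihydro-1H-inden-1-one (racemic) | COc1ccc(C2CC(=O)c3c(O)c(OC)cc(OC)c32)cc1OC | intermediate
11 | benzyl bromide | BrCc1ccccc1 | starting material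
12 | 7-(benzyloxy)-3-(3,4-dimethoxyphenyl)-4,6-dimethoxy-2,3-dihydro-1H-inden-1-one (racemic) | COc1ccc(C2CC(=O)c3c(OCc4ccccc4)c(OC)cc(OC)c32)cc1OC | intermediate
13 | 7-(benzyloxy)-3-(3,4-dimethoxyphenyl)-1-hydroxy-4,6-dimethoxy-2,3-dihydro-1H-inden-1-yl 3-chlorobenzenecarboperoxoate (Criegee adduct; racemic, mixture of diastereomers, not isolated) | COc1ccc(C2CC(O)(OOC(=O)c4cccc(Cl)c4)c3c(OCc5ccccc5)c(OC)cc(OC)c32)cc1OC | intermediate
14 | 8-(benzyloxy)-4-(3,4-dimethoxyphenyl)-5,7-dimethoxychroman-2-one (racemic) | COc1ccc(C2CC(=O)Oc3c(OCc4ccccc4)c(OC)cc(OC)c32)cc1OC | intermediate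
15 | 8-(benzyloxy)-4-(3,4-dimethoxyphenyl)-5,7-dimethoxy-2H-chromen-2-one | COc1ccc(-c2cc(=O)oc3c(OCc4ccccc4)c(OC)cc(OC)c23)cc1OC | intermediate
16 | 4-(3,4-dimethoxyphenyl)-8-hydroxy-5,7-dimethoxy-2H-chromen-2-one (8-hydroxy-5,7,3',4'-tetramethoxy-4-phenylcoumarin) | COc1ccc(-c2cc(=O)oc3c(O)c(OC)cc(OC)c23)cc1OC | target

**Total step count:** 10
**Longest linear sequence:** 10 steps (1 → 16)

**Steps most likely to fail**

Step 8. Addition of the peracid to a carbonyl deactivated by the ortho benzyloxy donor may be slower than two competing processes: oxygen transfer to the electron-rich arenes, and oxidation of the acid-formed enol at C2. Material would then be lost to ring hydroxylation and quinone formation. The fallback sets out from 3 and returns at 14. Oxygen is inserted on the simpler acyclic ketone, and the lactone ring is closed by hydroarylation instead of ring expansion. Phenol 3 is benzylated with 11 (K2CO3, DMF, 60 °C) to 1-[2-(benzyloxy)-3,5-dimethoxyphenyl]ethan-1-one F1. Baeyer–Villiger oxidation of this aryl methyl ketone (mCPBA, CH2Cl2, rt) should give 2-(benzyloxy)-3,5-dimethoxyphenyl acetate F2. Methanolysis (catalytic K2CO3, MeOH, rt) frees 2-(benzyloxy)-3,5-dimethoxyphenol F3. Acid-mediated hydroarylation–lactonisation of commercial (E)-3,4-dimethoxycinnamic acid with this phenol (TFA–CH2Cl2, rt) is a known route to 4-aryl-3,4-dihydrocoumarins. It should alkylate the only free carbon ortho to the hydroxyl, which is also ortho and para to the two methoxy groups, and close the lactone to 14. The benzyl ether is not heated here and has no ortho carbonyl group.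

Step 5. The β-cation is strongly stabilised by the 4-methoxy donor and ring A is deactivated by the protonated carbonyl. Ring closure may therefore lag behind acid-induced oligomerisation or retro-aldol cleavage of the chalcone. The fallback sets out from 4 and returns at 8, and C3–C3a is made by palladium instead of by a cation. NBS in MeCN should brominate 4 at C6' (para to the 3'-methoxy and ortho to the 5'-methoxy group, the site between the two methoxy groups being more crowded) to give 1-(2-bromo-3,5,6-trimethoxyphenyl)ethan-1-one F4. Claisen–Schmidt condensation with 5 (KOH, EtOH, rt) gives (E)-1-(2-bromo-3,5,6-trimethoxyphenyl)-3-(3,4-dimethoxyphenyl)prop-2-en-1-one F5. Intramolecular reductive Heck cyclisation (Pd(OAc)2, PPh3, HCO2Na, DMF, 100 °C) is a known conversion of 2'-halochalcones into 3-arylindan-1-ones. It should join C6' to the β-carbon and deliver hydride to the α-carbon to give 8.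

Step 6. Site selectivity among five aryl methyl ethers may be lost. The carbonyl–O7 chelate of a five-membered-ring ketone has a wide bite, and the vicinal dimethoxy units can also bind boron, which would lead to over-demethylation. The fallback sets out from 3 and returns at 10, and the oxygen is marked from the outset by a secondary alkyl ether. Phenol 3 is alkylated with 2-bromopropane (K2CO3, DMF, 60 °C) to 1-(2-isopropoxy-3,5-dimethoxyphenyl)ethan-1-one F6. Claisen–Schmidt condensation with 5 gives (E)-3-(3,4-dimethoxyphenyl)-1-(2-isopropoxy-3,5-dimethoxyphenyl)prop-2-en-1-one F7. Cyclisation in CF3CO2H, kept at the lowest temperature that still closes the ring, gives 3-(3,4-dimethoxyphenyl)-7-isopropoxy-4,6-dimethoxy-2,3-dihydro-1H-inden-1-one F8. BCl3 (CH2Cl2, −78 → 0 °C), which cleaves aryl isopropyl ethers much faster than aryl methyl ethers, should then release 10.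

**Further compounds**
F1 | step 8 | 1-[2-(benzyloxy)-3,5-dimethoxyphenyl]ethan-1-one | CC(=O)c1cc(OC)cc(OC)c1OCc1ccccc1
F2 | step 8 | 2-(benzyloxy)-3,5-dimethoxyphenyl acetate | CC(=O)Oc1cc(OC)cc(OC)c1OCc1ccccc1
F3 | step 8 | 2-(benzyloxy)-3,5-dimethoxyphenol | Oc1cc(OC)cc(OC)c1OCc1ccccc1
F4 | step 5 | 1-(2-bromo-3,5,6-trimethoxyphenyl)ethan-1-one | CC(=O)c1c(Br)c(OC)cc(OC)c1OC
F5 | step 5 | (E)-1-(2-bromo-3,5,6-trimethoxyphenyl)-3-(3,4-dimethoxyphenyl)prop-2-en-1-one | COc1ccc(/C=C/C(=O)c2c(Br)c(OC)cc(OC)c2OC)cc1OC
F6 | step 6 | 1-(2-isopropoxy-3,5-dimethoxyphenyl)ethan-1-one | CC(=O)c1cc(OC)cc(OC)c1OC(C)C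
F7 | step 6 | (E)-3-(3,4-dimethoxyphenyl)-1-(2-isopropoxy-3,5-dimethoxyphenyl)prop-2-en-1-one | COc1ccc(/C=C/C(=O)c2cc(OC)cc(OC)c2OC(C)C)cc1OC
F8 | step 6 | 3-(3,4-dimethoxyphenyl)-7-isopropoxy-4,6-dimethoxy-2,3-dihydro-1H-inden-1-one (racemic) | COc1ccc(C2CC(=O)c3c(OC(C)C)c(OC)cc(OC)c32)cc1OC
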